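Oak cannot have stalled for want of starting material or reagent: over its last 3 readings starting material, the limiting reagent, still averages 63.2%, and because each starting material used takes one reagent with it, 85.3% of the reagent stands beside it.

all flasks: free catalyst 13 mol%
- oak: starting material 0.10 M; reagent 2.5 equiv; temperature −20 °C; the very flask that is asked about, followed so far
- elm: starting material 0.20 M; reagent 2.5 equiv; temperature −14 °C; run made earlier
- flask: starting material 0.10 M; reagent 2.50 equiv; temperature −20 °C; time 8.0 min

oak run (percent of the starting material charged)

| time / min | product / % | starting material / % |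
|---|---|---|
| 0.333 | 9.1 | 90.6 |
| 1.00 | 17.6 | 81.1 |
| 2.00 | 24.9 | 71.3 |
| 3.00 | 27.8 | 66.0 |
| 4.00 | 28.2 | 64.0 |
| 5.00 | 29.7 | 63.2 |
| 6.00 | 32.4 | 62.4 |

elm run (percent of the starting material charged)

| time / s | product / % | starting material / % |
|---|---|---|
| 15.0 | 29.9 | 69.5 |
| 30.0 | 37.0 | 60.7 |
| 40.0 | 37.6 | 56.8 |
| 60.0 | 38.8 | 54.1 |
| 80.0 | 36.4 | 51.1 |
| 90.0 | 38.2 | 50.4 |

(each reading ± 1 percentage point)

- removed product is counted in
- steps under discussion: starting material + reagent + free catalyst <-> product + free catalyst; free catalyst + product -> spent catalyst; free catalyst <-> dormant form
- additions bring no volume worth counting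

- Wednesday's: at 8.0 min raise the temperature by 15 K, then wait 15 min
- Saturday's: at 8.0 min add reagent, 100% of the amount charged, then wait 15 min
- Sunday's: at 8.0 min add free catalyst, 100% of the amount charged, then wait 15 min
- Thursday's: change nothing and wait 15 min more
- Monday's: at 8.0 min take out 90% of the product then present, then wait 15 min

- product, in percent of the starting material first charged, at 8.0 min
- which option adds most product ("none" when 2 percentage points or less is all one gets) (Wednesday's / Saturday's / Sunday's / Thursday's / Monday's / none)
- product present, with what was taken out counted in, in percent of the starting material first charged, after Wednesday's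
- product present, with what was taken out counted in, in percent of the starting material first charged, after Saturday's

So look for what stays nearly constant once product flattens. Oak's product averages 30.1% over those readings, and you can freeze 2.23 L mol⁻¹ as the stall quotient, product concentration over starting material concentration times reagent concentration.

There are two ways to oak's product at 8.0 min. The first simply carries the flat readings forward, which gives 30.1%. The second is independent of oak's product: elm's last 3 readings average 37.8% product and 51.9% starting material, so elm's quotient reads 1.81 L mol⁻¹. Put into oak's starting material and reagent, that gives 24.3%.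

The two ways part. But elm ran at −14 °C against oak's −20 °C and at 0.20 M against oak's 0.10 M, and its quotient is lower than oak's, so the second way carries a number from a flask that differs in two settings. That way cheats, and my own reckoning stays at 30.1%. Elm's balance also lacks 10.3%, beside a loading of 13 mol%, as free catalyst taking one product each into spent catalyst would leave it.

The forecast gave 32% (30% to 35%), chose Saturday's, and put Wednesday's at 24% (17% to 33%) and Saturday's at 44% (36% to 50%). Its ground: “The runs point to equilibrium, not simple catalyst death, as what holds the product down”.

The flask gives 29.6%. The best option is Monday's, adding 12 percentage points, while Saturday's adds 7.5 points. Wednesday's ends at 21.0% and Saturday's at 37.2%.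

    starting material + reagent + free catalyst ⇌ product + free catalyst, rate k1*[starting material]*[reagent]*[free catalyst] forward; the back reaction follows from the equilibrium constant (K = 3.00 L mol⁻¹, k = 2.11 L² mol⁻² s⁻¹, Ea = 43.0 kJ mol⁻¹, ΔH = −31.0 kJ mol⁻¹)
    free catalyst + product → spent catalyst (k = 0.205 L mol⁻¹ s⁻¹, Ea = 36.0 kJ mol⁻¹)
    free catalyst ⇌ dormant form (K = 0.524, k = 0.0767 s⁻¹, Ea = 67.0 kJ mol⁻¹, ΔH = −53.0 kJ mol⁻¹)
    (constants at −20 °C)

In this flask the forward half-life of starting material lengthens from 3.1 min at 1.06 min to 16 min at 8.00 min, with 12.4% of the catalyst charged still free. By then product is made, net, at 0.934 of the rate it is used up, and the quotient stands at 2.36 L mol⁻¹, then 2.44 L mol⁻¹ at 80.0 min.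

Take the neighbour charged with 0.25 M: the frozen quotient, with the whole loading counted as spent at one product each, gives 42.0% starting material and 45.0% product. Computed, that neighbour holds 40.1% and 46.9%, with 99.9% of its catalyst spent.

(Readings and results are simulated with constants of no real substance; noise was put on by code.)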